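# Proposed total synthesis of CNP0204268.2 by ring-expanding semipinacol rearrangement of a bicyclopentyl epoxy alcohol

Locants follow spiro[4.5]decane numbering: C1 (ring A carbinol), C2 (ring A carbon with the side chain), C3, C4, C5 (spiro carbon), C6 (ring B methyl carbinol), C7, C8, C9 (alkylidene carbon), C10 (ring B CH with the 3-hydroxypropyl chain).

## Analysis of the target

The target 48 is a spiro[4.5]decane in which cyclopentane ring A (C1–C4) and cyclohexane ring B (C6–C10) share the quaternary carbon C5. Ring A carries the secondary alcohol at C1 and, at C2, a (2E,4E)-triene chain whose first alkene carbon bears the acetoxymethyl group and whose far end is a 2-substituted 1,3-diene with a prenyl-type tail. Ring B carries the tertiary methyl carbinol C6 and the methine C10 with its 3-hydroxypropyl chain on the two carbons flanking C5, and at C9 an exocyclic tetrasubstituted enal whose formyl group lies on the C10 side (Z). The five stereocentres (1S, 2S, 5S, 6S, 10R) are clustered at the spiro carbon: the C1 hydroxyl is trans to the C2 chain and syn to C6, the C6 hydroxyl lies on the ring B face occupied by C1, and C10 lies on the ring A face opposite the C1 hydroxyl. The sensitive groups are the primary allylic acetate at the end of a conjugated triene (labile to zerovalent palladium, acid and base), the enal (vinylogous epimerisation of C10, conjugate addition of the neighbouring primary alcohol) and the 2-substituted diene. One acetate stands beside three free hydroxyls, so the ester has to be placed while the other oxygens are masked and the last unmasking cannot be basic. The hard parts are the quaternary C5 with three stereogenic neighbours, the geometry of the tetrasubstituted enal and the late attachment of the triene. The strategy rests on one feature: C5 lies between the oxygen-bearing C1 of ring A and the oxygen-bearing C6 of ring B, with the C5–C10 bond on its other side, which is the array left when a ring bond of a carbinol migrates to the neighbouring carbon of a 2,3-epoxy alcohol.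

## Retrosynthetic reasoning

**48 back to 46.** The enal is formed last, by oxidation of the allylic alcohol of 47, because an enal would not survive the carbanion and hydride chemistry of the side-chain construction. 47 comes from 46 by removal of three silicon groups in one fluoride operation. No skeletal bond is cut here; what is gained is that the acetate of 46 is installed when every other oxygen is blocked.

**46 back to 35 and 40.** The C=C bond between the first and second carbon of the C2 side chain is cut (46 from 45 from 44, then 44 to 35 plus 40). The carbon attached to C2 is the α-carbon of the aldehyde 34, so an aldol condensation forms this bond, and the thermodynamic geometry of a 2-substituted enal (formyl trans to the dienyl chain) is exactly the one needed. A cut further out would require a stereodefined trisubstituted alkenyl metal on ring A, which is harder to reach. The dienal 40 is cut between its C2 and C3 into the enol triflate 38 (from ketone 36) and 39.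

**35 back to 32.** The imine 35 comes from aldehyde 34, this from alcohol 33, and 33 from the benzyl ether 32. The benzyl group is kept until ring B is complete because it is the only ether that passes through the Lewis acid, hydride and peracid steps and is still orthogonal to silicon.

**32 back to 26.** The exocyclic alkene of 32 is traced to the diene 31 by taking away two hydrogens (1,4), and 31 is cut at the C9–C(sp2) bond into the enol triflate 28 and the boronate 30 (from 29). A direct olefination of the C9 ketone 26 would give a tetrasubstituted alkene of uncontrolled geometry. Adding hydrogen to the two ends of an s-cis diene instead puts the new methyl group on the C8 side by necessity. 28 comes from 26 by kinetic enolisation toward C8.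

**26 back to 24.** The C9 carbonyl is traced to the C–Si bond of 24 (through alcohol 25). Silicon is used as the masked oxygen because a real oxygen at this position would be β to the ketone of 12 and would eliminate, and would also retard the shift of the neighbouring carbon in the key step.

**24 back to 20.** The methyl carbinol is traced to the ketone 20 (24 from diol 23, epoxide 22, alkene 21). The C6 methyl carbon is brought in as a methylene and the oxygen is delivered from the C1 hydroxyl, so the configuration at C6 is relayed from C1 and not left to the facial bias of a hindered ketone.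

**20 back to 19 (key disconnection).** The C5–C10 bond is cut and C10 is reattached to C6, which contracts ring B to a cyclopentanol; the C1 oxygen is closed onto C5 as an oxirane. This turns the spirocycle into two five-membered rings joined by one bond. The forward reaction has to break the oxirane at its tertiary carbon and move the chain-bearing ring carbon to it with inversion.

**19 back to 6 and 12.** The oxirane of 19 comes from the alkene of 18 (from 17 and 15), and the bond between the two rings is cut into the alkenyl metal derived from stannane 6 and the ketone 12. The forward steps must deliver the epoxide oxygen trans to the ring A side chain; the carbinol configuration itself is lost later.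

**12 and 6 back to starting materials.** 12 is cut at C–Si and at the allyl–ring bond into 7, 8 and 9: an enantioselective conjugate silylation sets the silyl-bearing carbon and the enolate alkylation sets C10 trans to it. 6 comes from triflate 5, which is traced to enone 3 by an asymmetric conjugate reduction that gives the enolate on the required side, and 3 to 1 and 2.

## Alternatives that were turned down

**Alternative 1: samarium ketyl–enoate closure of ring A.** The C1–C2 bond is cut. In the forward step SmI2 reduces the neopentyl aldehyde of the ring B aldehyde–enoate A2 to a ketyl that adds 5-exo to the (E)-enoate and gives the trans cyclopentanol A1. In its favour, ketyl–olefin closures of this kind are reliable, the trans relation of C1–OH and the C2 arm comes directly, the C2 arm arrives as an acetic ester ready for alkylidenation, and the dithiane at C9 tolerates the reductant. Against it, A2 must already contain the quaternary C5 and both flanking stereocentres C6 and C10, so the hardest part of the molecule is moved and not solved. A2 is also a β-hydroxy aldehyde with a quaternary α-carbon (retro-aldol risk), and the face of the ketyl relative to C5 is controlled only by a conformational preference between two similar ring arms. On the ring A oxygenation pattern and the oxidation level of the C2 arm this route is as good as or better than the chosen one. The chosen strategy offers instead the formation of C5 and ring B in one stereospecific step from two simple rings.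

**Alternative 2: lactone-tethered olefination for the enal.** The exocyclic C9=C bond is cut. The phosphonopropionate A4 is to close onto the C9 ketone by an intramolecular Horner–Wadsworth–Emmons reaction and give the eight-membered unsaturated lactone A3. Its strength is real: the ring forces the acyl carbon to the C10 side, so the geometry is guaranteed by connectivity, a stronger guarantee than any intermolecular olefination can give. Against it, an eight-membered ring has to form at a hindered ketone in competition with oligomerisation, the amine base can epimerise C10 next to the ketone, the hydroxypropyl oxygen must be freed early, and the lactone has to be reduced and re-oxidised. It also says nothing about how C5 is made. The chosen route reaches the same C9 ketone (26) and answers the geometry by 1,4-hydrogenation of the s-cis diene 31, which is stereospecific without any ring strain.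

**Alternative 3: asymmetric conjugate addition–aldol cascade for ring B.** The C10–chain bond and the C5–C6 bond are cut. A copper–phosphoramidite catalyst adds the silyloxypropyl group of a dialkylzinc to the exocyclic enone carbon of A6, and the zinc enolate closes onto the methyl ketone to give the spiro ketol A5. It is the most step-economic way to ring B: C5, C6 and C10 are set in one catalytic operation and the methyl carbinol arrives directly, where the chosen route spends three steps on C6. Against it, the β-carbon of A6 is neopentylic (it is attached to the dithiane carbon), the aldol onto a ketone is reversible, and the relative configuration of C5 and C6 to C10 depends on a single closed transition state that cannot be corrected afterwards. Ring A of A5 is bare, so C2 and C1 would then have to be set by alkylation and reduction next to the quaternary centre. The chosen strategy carries the C2 stereocentre in from the beginning and lets it direct the epoxide face, and with it C1 and C5.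

Key step: step 9

Remark (assumption): CNP0204268.2 is taken to be exactly the stereoisomer of the SMILES. For each enantioselective catalyst the ligand antipode called for is the one assumed to give the drawn configuration, and the other antipode would be used if the sense proved opposite.

## Route

Step 1
Reactants: 1 3-bromocyclopent-2-en-1-one; 2 potassium [2-(benzyloxy)ethyl]trifluoroborate
Product: 3 3-[2-(benzyloxy)ethyl]cyclopent-2-en-1-one
Conditions: PdCl2(dppf) (5 mol %), Cs2CO3, toluene/H2O, 80 °C
Reagents that add atoms: none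
Why: Suzuki–Miyaura coupling of a primary alkyltrifluoroborate with a β-bromo enone; oxidative addition into the vinylogous acyl bromide is fast and the bidentate phosphine holds back β-hydride elimination.

Step 2
Reactants: 3 3-[2-(benzyloxy)ethyl]cyclopent-2-en-1-one
Product: 5 (3S)-3-[2-(benzyloxy)ethyl]cyclopent-1-en-1-yl trifluoromethanesulfonate, via bis-enoxysilane 4 (not isolated)
Conditions: CuCl (5 mol %), NaOt-Bu (5 mol %), (R)-p-tol-BINAP (5 mol %), Ph2SiH2 (0.55 equiv), toluene, 0 °C; then PhNTf2, CsF, DME, rt
Reagents that add atoms: N-phenylbis(trifluoromethanesulfonimide), O=S(=O)(N(c1ccccc1)S(=O)(=O)C(F)(F)F)C(F)(F)F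
Why: Copper hydride-catalysed asymmetric conjugate reduction of a 3-alkylcyclopentenone: the chiral bisphosphine–CuH delivers hydride to one face of the β-carbon and sets C3, and the silane traps the enolate as the silyl enol ether on the C1–C2 side only. Fluoride-triggered O-sulfonylation then converts this regiodefined enol ether into the enol triflate without enolate equilibration.

Step 3
Reactants: 5 (3S)-3-[2-(benzyloxy)ethyl]cyclopent-1-en-1-yl trifluoromethanesulfonate
Product: 6 {(3S)-3-[2-(benzyloxy)ethyl]cyclopent-1-en-1-yl}trimethylstannane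
Conditions: Me3SnSnMe3, Pd(PPh3)4 (5 mol %), LiCl, THF, 60 °C
Reagents that add atoms: hexamethylditin, C[Sn](C)(C)[Sn](C)(C)C
Why: Palladium-catalysed stannylation of an alkenyl triflate (Stille-type coupling with a distannane); the stereocentre is remote from the reacting carbon.

Step 4
Reactants: 7 cyclopent-2-en-1-one; 8 2-[dimethyl(phenyl)silyl]-4,4,5,5-tetramethyl-1,3,2-dioxaborolane; 9 allyl iodide
Product: 12 (2S,3S)-3-[dimethyl(phenyl)silyl]-2-(prop-2-en-1-yl)cyclopentan-1-one, via boron enolate 10 (not isolated), via lithium enoxyborate 11 (not isolated)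
Conditions: CuCl (2 mol %), chiral imidazolinium salt (N-heterocyclic carbene precursor, 2 mol %), NaOt-Bu (4 mol %), THF, −78 °C; then MeLi, −78 °C; then 9, DMPU, −78 → −30 °C
Reagents that add atoms: none
Why: Enantioselective copper-catalysed conjugate silyl transfer from the Si–B reagent sets C3 and leaves the regiodefined boron enolate; methyllithium converts it into the nucleophilic enoxyborate, which is allylated at C2 anti to the bulky silyl group (enolate alkylation) to give the trans ketone. Allyl iodide is used because a saturated 3-silyloxypropyl iodide would alkylate a cyclopentanone enolate too slowly to outrun proton exchange; the chain oxygen is added in step 6.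

Step 5
Reactants: 6 {(3S)-3-[2-(benzyloxy)ethyl]cyclopent-1-en-1-yl}trimethylstannane; 12 (2S,3S)-3-[dimethyl(phenyl)silyl]-2-(prop-2-en-1-yl)cyclopentan-1-one
Product: 15 (1S,2S,3S)-1-{(3S)-3-[2-(benzyloxy)ethyl]cyclopent-1-en-1-yl}-3-[dimethyl(phenyl)silyl]-2-(prop-2-en-1-yl)cyclopentan-1-ol, via alkenyllithium 13 (not isolated), via alkenylcerium dichloride 14 (not isolated)
Conditions: 6, MeLi, THF, −78 °C; CeCl3, THF, −78 °C; then 12, −78 → −40 °C
Reagents that add atoms: none
Why: Tin–lithium exchange and transmetalation to cerium give a weakly basic alkenyl nucleophile that adds 1,2 to the enolisable ketone (organocerium carbonyl addition) from the face anti to the neighbouring allyl group. The carbinol configuration has no consequence later, because this carbon becomes the C6 carbonyl in step 9.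

Step 6
Reactants: 15 tertiary allylic alcohol
Product: 17 (1S,2S,3S)-1-{(3S)-3-[2-(benzyloxy)ethyl]cyclopent-1-en-1-yl}-3-[dimethyl(phenyl)silyl]-2-(3-hydroxypropyl)cyclopentan-1-ol, via trialkylborane 16 (not isolated)
Conditions: 9-BBN, THF, 0 °C → rt; then NaOH, H2O2, 0 °C
Reagents that add atoms: hydrogen peroxide, OO
Why: Hydroboration–oxidation; 9-BBN reacts with the monosubstituted alkene and not the trisubstituted cyclopentene, and boron goes to the terminal carbon.

Step 7
Reactants: 17 diol
Product: 18 (1S,2S,3S)-1-{(3S)-3-[2-(benzyloxy)ethyl]cyclopent-1-en-1-yl}-3-[dimethyl(phenyl)silyl]-2-{3-[(triisopropylsilyl)oxy]propyl}cyclopentan-1-ol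
Conditions: i-Pr3SiCl, imidazole, DMF, rt
Reagents that add atoms: chlorotriisopropylsilane, CC(C)[Si](Cl)(C(C)C)C(C)C
Why: Silylation of the primary alcohol; the tertiary allylic alcohol is too hindered to react. The triisopropylsilyl ether is chosen because it withstands the Lewis acid of step 9 and the acetic acid medium of step 14.

Step 8
Reactants: 18 silyl ether
Product: 19 (1S,2S,3S)-1-{(1R,4S,5S)-4-[2-(benzyloxy)ethyl]-6-oxabicyclo[3.1.0]hexan-1-yl}-3-[dimethyl(phenyl)silyl]-2-{3-[(triisopropylsilyl)oxy]propyl}cyclopentan-1-ol
Conditions: VO(acac)2 (5 mol %), t-BuOOH, CH2Cl2, 0 °C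
Reagents that add atoms: tert-butyl hydroperoxide, CC(C)(C)OO
Why: Vanadium-catalysed hydroxyl-directed epoxidation of the tertiary allylic alcohol. The carbinol can rotate to either alkene face, so the face is chosen by the substituent on the allylic ring A carbon, and oxygen should be delivered anti to the 2-(benzyloxy)ethyl chain.

Step 9
Reactants: 19 epoxy alcohol
Product: 20 (1S,2S,5S,9S,10S)-2-[2-(benzyloxy)ethyl]-9-[dimethyl(phenyl)silyl]-1-hydroxy-10-{3-[(triisopropylsilyl)oxy]propyl}spiro[4.5]decan-6-one
Conditions: BF3·OEt2 (1.1 equiv), CH2Cl2, −78 °C; NaHCO3 quench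
Reagents that add atoms: none
Why: BF3 binds the oxirane oxygen of 19 and the C–O bond at the fully substituted oxirane carbon lengthens; as positive charge builds there, the cyclopentanol ring bond that lies anti-periplanar to the breaking C–O bond shifts, the chain-bearing carbon moving from the carbinol carbon to the oxirane carbon while the carbinol oxygen becomes the C6 carbonyl. The closest known reaction type is the Lewis acid-promoted semipinacol rearrangement of 2,3-epoxy alcohols to β-hydroxy ketones with ring expansion of a 1-(oxiranyl)cycloalkanol. Ring B is closed not by a cyclisation but by a one-carbon ring expansion (1,2-alkyl shift) of the cyclopentanol to the cyclohexanone, the new bond being C5–C10. The one new stereocentre, spiro C5, results from inversion at the oxirane carbon and is therefore fixed by the oxirane configuration set in step 8; C10 migrates with retention and C1 keeps the oxirane oxygen with its configuration. The step needs ionisation at the tertiary and not the secondary oxirane carbon, which cation stability secures. It also needs migration of the substituted ring carbon and not the ring CH2, which is secured by the higher migratory aptitude of the more substituted carbon, reinforced by donation from the adjacent C–Si bond into the electron-poor migrating terminus (β-silicon effect). Either carbinol epimer of 19 would give the same ketone, since the carbinol carbon becomes trigonal.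

Step 10
Reactants: 20 spiro ketol
Product: 21 2-[2-(benzyloxy)ethyl]-9-[dimethyl(phenyl)silyl]-6-methylidene-10-{3-[(triisopropylsilyl)oxy]propyl}spiro[4.5]decan-1-ol (stereocentres as in 20)
Conditions: Zn, CH2Br2, TiCl4, THF/CH2Cl2, 0 °C → rt
Reagents that add atoms: dibromomethane, BrCBr
Why: Takai–Lombardo methylenation; the non-basic titanium–zinc methylene reagent converts the hindered ketone next to the quaternary carbon without the retro-aldol cleavage that a basic ylide could cause in this β-hydroxy ketone.

Step 11
Reactants: 21 methylidene alcohol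
Product: 22 spiro-oxirane at C6 of 21 (oxirane oxygen on the ring B face syn to C1, oxirane CH2 anti; other stereocentres as in 20)
Conditions: VO(acac)2 (10 mol %), t-BuOOH, CH2Cl2, rt
Reagents that add atoms: tert-butyl hydroperoxide, CC(C)(C)OO
Why: Vanadium-catalysed epoxidation directed by the homoallylic C1 hydroxyl; the vanadate ester on C1 reaches only the alkene face on the C1 side of ring B, so the new C6–O bond is placed syn to C1 and C6 is set.

Step 12
Reactants: 22 spiro-oxirane
Product: 23 2-[2-(benzyloxy)ethyl]-9-[dimethyl(phenyl)silyl]-6-methyl-10-{3-[(triisopropylsilyl)oxy]propyl}spiro[4.5]decane-1,6-diol (6S, 6-OH syn to C1; other stereocentres as in 20)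
Conditions: LiAlH4, THF, 0 → 50 °C
Reagents that add atoms: none
Why: Hydride opening of the 1,1-disubstituted oxirane at its CH2 carbon (SN2 epoxide reduction) gives the tertiary methyl carbinol and leaves the C6 configuration untouched.

Step 13
Reactants: 23 1,6-diol
Product: 24 1,6-O-(di-tert-butylsilylene) acetal of 23
Conditions: t-Bu2Si(OTf)2, 2,6-lutidine, CH2Cl2, 0 → 40 °C
Reagents that add atoms: di-tert-butylsilyl bis(trifluoromethanesulfonate), CC(C)(C)[Si](OS(=O)(=O)C(F)(F)F)(OS(=O)(=O)C(F)(F)F)C(C)(C)C
Why: Silylene acetal formation; the C1 and C6 hydroxyls are syn across the spiro carbon and close a six-membered dioxasilinane. It masks the secondary alcohol before the oxidation of step 15 and is later removed by fluoride together with the other silyl groups.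

Step 14
Reactants: 24 silylene acetal
Product: 25 silylene acetal with 9-OH in place of the 9-silyl group (retention at C9)
Conditions: KBr, AcOOH, NaOAc, AcOH, rt
Reagents that add atoms: peracetic acid, CC(=O)OO
Why: Fleming–Tamao oxidation: ipso-bromodesilylation of the phenyl group and peracid-induced 1,2-shift from silicon to oxygen replace C–Si by C–OH with retention. It is placed here because the molecule holds no alkene and no ketone at this stage.

Step 15
Reactants: 25 C9 alcohol
Product: 26 C9 ketone (spiro[4.5]decan-9-one; C10 and the other stereocentres as in 20)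
Conditions: Dess–Martin periodinane, NaHCO3, CH2Cl2, rt
Reagents that add atoms: none
Why: Dess–Martin oxidation of the only free alcohol; the buffered, non-basic medium preserves the α-stereocentre C10.

Step 16
Reactants: 26 C9 ketone
Product: 28 C8–C9 enol triflate of 26 (9-trifluoromethanesulfonyloxy-spiro[4.5]dec-8-ene), via potassium enolate 27 (not isolated)
Conditions: KN(SiMe3)2, THF, −78 °C; PhNTf2, −78 → 0 °C
Reagents that add atoms: N-phenylbis(trifluoromethanesulfonimide), O=S(=O)(N(c1ccccc1)S(=O)(=O)C(F)(F)F)C(F)(F)F
Why: Kinetic enolate formation and O-triflation; the hindered amide removes a proton from the C8 methylene and not the tertiary C10–H, so C10 is untouched and the alkene is placed at C8–C9.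

Step 17
Reactants: 29 tert-butyldimethyl(prop-2-yn-1-yloxy)silane
Product: 30 tert-butyldimethyl{[2-(4,4,5,5-tetramethyl-1,3,2-dioxaborolan-2-yl)prop-2-en-1-yl]oxy}silane
Conditions: B2pin2, CuCl (5 mol %), SIMes·HCl (5 mol %), NaOt-Bu (10 mol %), MeOH, THF, 0 °C → rt
Reagents that add atoms: bis(pinacolato)diboron, CC1(C)OB(OC1(C)C)B1OC(C)(C)C(C)(C)O1
Why: Copper–boryl addition to a terminal alkyne followed by protonation (protoboration); with an N-aryl carbene ligand and a propargylic ether, boron is expected at the internal carbon.

Step 18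
Reactants: 28 enol triflate; 30 alkenylboronate
Product: 31 diene: 28 with 3-[(tert-butyldimethylsilyl)oxy]prop-1-en-2-yl at C9 in place of the triflate
Conditions: PdCl2(dppf) (5 mol %), Cs2CO3, THF/H2O, 50 °C
Reagents that add atoms: none
Why: Suzuki–Miyaura coupling of an alkenyl triflate with an alkenylboronate installs the three-carbon unit as a 2,3-disubstituted 1,3-diene.

Step 19
Reactants: 31 diene
Product: 32 (9Z)-9-{1-[(tert-butyldimethylsilyl)oxy]propan-2-ylidene} compound (tetrasubstituted exocyclic alkene, CH2OSi on the C10 side, CH3 on the C8 side)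
Conditions: (η6-naphthalene)Cr(CO)3 (20 mol %), H2 (5 atm), THF, 45 °C
Reagents that add atoms: none
Why: Chromium tricarbonyl-catalysed 1,4-hydrogenation of a 1,3-diene; the Cr(CO)3 fragment binds the diene only in its s-cis form and adds hydrogen to its two ends. The former =CH2 therefore becomes the methyl group on the C8 side and the silyloxymethyl group stays on the C10 side, which is the geometry of the target; isolated alkenes are not reduced.

Step 20
Reactants: 32 benzyl ether
Product: 33 primary alcohol (C2 chain CH2CH2OH)
Conditions: lithium 4,4'-di-tert-butylbiphenylide (LiDBB), THF, −78 °C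
Reagents that add atoms: none
Why: Reductive debenzylation by an arene radical anion (dissolving-metal type); the electron is accepted by the benzyl arene and not by the isolated tetrasubstituted alkene, and silyl ethers are inert.

Step 21
Reactants: 33 primary alcohol
Product: 34 aldehyde (C2 chain CH2CHO)
Conditions: Dess–Martin periodinane, NaHCO3, CH2Cl2, 0 °C → rt
Reagents that add atoms: none
Why: Dess–Martin oxidation of the only free alcohol; the stereocentre C2 is β to the new carbonyl and cannot epimerise.

Step 22
Reactants: 34 aldehyde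
Product: 35 (E)-N-cyclohexylimine of 34
Conditions: c-C6H11NH2, 4 Å molecular sieves, Et2O, rt
Reagents that add atoms: cyclohexylamine, NC1CCCCC1
Why: Imine condensation; the imine makes the α-methylene a regiodefined nucleophile for the crossed aldol of step 25.

Step 23
Reactants: 36 6-methylhept-5-en-2-one
Product: 38 6-methylhepta-1,5-dien-2-yl trifluoromethanesulfonate, via lithium enolate 37 (not isolated)
Conditions: LiN(i-Pr)2, THF, −78 °C; PhNTf2, −78 → 0 °C
Reagents that add atoms: N-phenylbis(trifluoromethanesulfonimide), O=S(=O)(N(c1ccccc1)S(=O)(=O)C(F)(F)F)C(F)(F)F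
Why: Kinetic deprotonation of the methyl ketone at the methyl group and O-triflation give the terminal enol triflate.

Step 24
Reactants: 38 dienyl triflate; 39 acrolein
Product: 40 (2E)-8-methyl-4-methylidenenona-2,7-dienal
Conditions: Pd(OAc)2 (5 mol %), PPh3 (10 mol %), Et3N, DMF, 60 °C
Reagents that add atoms: none
Why: Heck reaction of an alkenyl triflate with an electron-poor alkene; syn insertion and syn β-hydride elimination give the (E)-enal.

Step 25
Reactants: 35 imine; 40 dienal
Product: 44 (2E,4E)-2-[ring A C2]-10-methyl-6-methylideneundeca-2,4,9-trienal (ring part as in 32), via lithium azaenolate 41 (not isolated), via lithium aldolate imine 42 (not isolated), via hydroxy aldehyde 43 (not isolated)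
Conditions: LiN(i-Pr)2, THF, −78 → 0 °C; 40, −78 °C; then aq. (CO2H)2, THF, rt
Reagents that add atoms: none
Why: Wittig directed aldol condensation: the lithiated imine adds 1,2 to the non-enolisable dienal, and aqueous oxalic acid hydrolyses the imine and eliminates water from the allylic β-hydroxy aldehyde. The 2-substituted enal forms under thermodynamic control with the formyl group trans to the dienyl chain, which is the required geometry.

Step 26
Reactants: 44 trienal
Product: 45 (2E,4E)-trienol (C1' CH2OH)
Conditions: NaBH4, CeCl3·7H2O, MeOH/THF, −40 °C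
Reagents that add atoms: none
Why: Luche reduction gives clean 1,2-reduction of the cross-conjugated enal.

Step 27
Reactants: 45 allylic alcohol
Product: 46 allylic acetate
Conditions: Ac2O, pyridine, DMAP (cat.), CH2Cl2, 0 °C
Reagents that add atoms: acetic anhydride, CC(=O)OC(C)=O
Why: Acylation of the only free hydroxyl; every other oxygen is silylated, so the acetate position is unambiguous.

Step 28
Reactants: 46 acetate
Product: 47 tetraol monoacetate (C1-OH, C6-OH, 3-hydroxypropyl, ring B allylic CH2OH)
Conditions: HF·pyridine, pyridine, THF, 0 °C → rt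
Reagents that add atoms: none
Why: Fluoride-mediated desilylation removes the silyl ethers and the silylene acetal in one operation; the buffered, non-basic medium leaves the allylic acetate in place.

Step 29
Reactants: 47 tetraol monoacetate
Product: 48 CNP0204268.2
Conditions: MnO2, CH2Cl2, rt
Reagents that add atoms: none
Why: Manganese dioxide oxidises only the allylic alcohol on the tetrasubstituted alkene to the enal; the saturated primary, secondary and tertiary alcohols and the acetate are not touched, and the alkene geometry is kept.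

## Compound list

1 | 3-bromocyclopent-2-en-1-one | O=C1C=C(Br)CC1 | starting material
2 | potassium [2-(benzyloxy)ethyl]trifluoroborate | [K+].F[B-](F)(F)CCOCc1ccccc1 | starting material
3 | 3-[2-(benzyloxy)ethyl]cyclopent-2-en-1-one | O=C1C=C(CCOCc2ccccc2)CC1 | intermediate
4 | bis({(3S)-3-[2-(benzyloxy)ethyl]cyclopent-1-en-1-yl}oxy)diphenylsilane | c1ccccc1COCC[C@@H]1CCC(O[Si](c2ccccc2)(c2ccccc2)OC2=C[C@H](CCOCc3ccccc3)CC2)=C1 | intermediate
5 | (3S)-3-[2-(benzyloxy)ethyl]cyclopent-1-en-1-yl trifluoromethanesulfonate | c1ccccc1COCC[C@@H]1CCC(OS(=O)(=O)C(F)(F)F)=C1 | intermediate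
6 | {(3S)-3-[2-(benzyloxy)ethyl]cyclopent-1-en-1-yl}trimethylstannane | c1ccccc1COCC[C@@H]1CCC([Sn](C)(C)C)=C1 | intermediate
7 | cyclopent-2-en-1-one | O=C1C=CCC1 | starting material
8 | 2-[dimethyl(phenyl)silyl]-4,4,5,5-tetramethyl-1,3,2-dioxaborolane | CC1(C)OB(OC1(C)C)[Si](C)(C)c1ccccc1 | starting material
9 | allyl iodide (3-iodoprop-1-ene) | C=CCI | starting material
10 | 2-({(3S)-3-[dimethyl(phenyl)silyl]cyclopent-1-en-1-yl}oxy)-4,4,5,5-tetramethyl-1,3,2-dioxaborolane (boron enolate) | CC1(C)OB(OC2=C[C@@H]([Si](C)(C)c3ccccc3)CC2)OC1(C)C | intermediate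
11 | lithium methyl borate of 10 (lithium enoxyborate) | [Li+].CC1(C)O[B-](C)(OC2=C[C@@H]([Si](C)(C)c3ccccc3)CC2)OC1(C)C | intermediate
12 | (2S,3S)-3-[dimethyl(phenyl)silyl]-2-(prop-2-en-1-yl)cyclopentan-1-one (trans) | O=C1[C@H](CC=C)[C@@H]([Si](C)(C)c2ccccc2)CC1 | intermediate
13 | {(3S)-3-[2-(benzyloxy)ethyl]cyclopent-1-en-1-yl}lithium | c1ccccc1COCC[C@@H]1CCC([Li])=C1 | intermediate
14 | dichloro{(3S)-3-[2-(benzyloxy)ethyl]cyclopent-1-en-1-yl}cerium | c1ccccc1COCC[C@@H]1CCC([Ce](Cl)Cl)=C1 | intermediate
15 | (1S,2S,3S)-1-{(3S)-3-[2-(benzyloxy)ethyl]cyclopent-1-en-1-yl}-3-[dimethyl(phenyl)silyl]-2-(prop-2-en-1-yl)cyclopentan-1-ol | c1ccccc1COCC[C@@H]1CCC([C@@]2(O)[C@H](CC=C)[C@@H]([Si](C)(C)c3ccccc3)CC2)=C1 | intermediate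
16 | B-alkyl-9-borabicyclo[3.3.1]nonane from 15 (boron on the terminal chain carbon) | c1ccccc1COCC[C@@H]1CCC([C@@]2(O)[C@H](CCCB3C4CCCC3CCC4)[C@@H]([Si](C)(C)c3ccccc3)CC2)=C1 | intermediate
17 | (1S,2S,3S)-1-{(3S)-3-[2-(benzyloxy)ethyl]cyclopent-1-en-1-yl}-3-[dimethyl(phenyl)silyl]-2-(3-hydroxypropyl)cyclopentan-1-ol | c1ccccc1COCC[C@@H]1CCC([C@@]2(O)[C@H](CCCO)[C@@H]([Si](C)(C)c3ccccc3)CC2)=C1 | intermediate
18 | (1S,2S,3S)-1-{(3S)-3-[2-(benzyloxy)ethyl]cyclopent-1-en-1-yl}-3-[dimethyl(phenyl)silyl]-2-{3-[(triisopropylsilyl)oxy]propyl}cyclopentan-1-ol | c1ccccc1COCC[C@@H]1CCC([C@@]2(O)[C@H](CCCO[Si](C(C)C)(C(C)C)C(C)C)[C@@H]([Si](C)(C)c3ccccc3)CC2)=C1 | intermediate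
19 | (1S,2S,3S)-1-{(1R,4S,5S)-4-[2-(benzyloxy)ethyl]-6-oxabicyclo[3.1.0]hexan-1-yl}-3-[dimethyl(phenyl)silyl]-2-{3-[(triisopropylsilyl)oxy]propyl}cyclopentan-1-ol (oxirane trans to the ring A chain) | c1ccccc1COCC[C@@H]1CC[C@@]2([C@@]3(O)[C@H](CCCO[Si](C(C)C)(C(C)C)C(C)C)[C@@H]([Si](C)(C)c4ccccc4)CC3)O[C@@H]12 | intermediate
20 | (1S,2S,5S,9S,10S)-2-[2-(benzyloxy)ethyl]-9-[dimethyl(phenyl)silyl]-1-hydroxy-10-{3-[(triisopropylsilyl)oxy]propyl}spiro[4.5]decan-6-one | c1ccccc1COCC[C@@H]1CC[C@]2([C@H](CCCO[Si](C(C)C)(C(C)C)C(C)C)[C@@H]([Si](C)(C)c3ccccc3)CCC2=O)[C@H]1O | intermediate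
21 | 6-methylidene analogue of 20 (C6=CH2; stereocentres as in 20) | c1ccccc1COCC[C@@H]1CC[C@]2([C@H](CCCO[Si](C(C)C)(C(C)C)C(C)C)[C@@H]([Si](C)(C)c3ccccc3)CCC2=C)[C@H]1O | intermediate
22 | C6 spiro-oxirane of 21 (oxirane O syn to C1 on ring B, CH2 anti) | c1ccccc1COCC[C@@H]1CC[C@]2([C@H](CCCO[Si](C(C)C)(C(C)C)C(C)C)[C@@H]([Si](C)(C)c3ccccc3)CC[C@@]24CO4)[C@H]1O | intermediate
23 | 2-[2-(benzyloxy)ethyl]-9-[dimethyl(phenyl)silyl]-6-methyl-10-{3-[(triisopropylsilyl)oxy]propyl}spiro[4.5]decane-1,6-diol (6S; 6-OH syn to C1) | c1ccccc1COCC[C@@H]1CC[C@]2([C@H](CCCO[Si](C(C)C)(C(C)C)C(C)C)[C@@H]([Si](C)(C)c3ccccc3)CC[C@]2(C)O)[C@H]1O | intermediate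
24 | 1,6-O-(di-tert-butylsilylene) acetal of 23 | c1ccccc1COCC[C@@H]1CC[C@]2([C@H](CCCO[Si](C(C)C)(C(C)C)C(C)C)[C@@H]([Si](C)(C)c3ccccc3)CC[C@]2(C)O[Si](C(C)(C)C)(C(C)(C)C)O3)[C@H]13 | intermediate
25 | 9-hydroxy compound (24 with OH in place of the silyl group, retention at C9) | c1ccccc1COCC[C@@H]1CC[C@]2([C@H](CCCO[Si](C(C)C)(C(C)C)C(C)C)[C@@H](O)CC[C@]2(C)O[Si](C(C)(C)C)(C(C)(C)C)O3)[C@H]13 | intermediate
26 | 9-ketone of 25 | c1ccccc1COCC[C@@H]1CC[C@]2([C@H](CCCO[Si](C(C)C)(C(C)C)C(C)C)C(=O)CC[C@]2(C)O[Si](C(C)(C)C)(C(C)(C)C)O3)[C@H]13 | intermediate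
27 | potassium 8-en-9-olate of 26 | c1ccccc1COCC[C@@H]1CC[C@]2([C@H](CCCO[Si](C(C)C)(C(C)C)C(C)C)C([O-])=CC[C@]2(C)O[Si](C(C)(C)C)(C(C)(C)C)O3)[C@H]13.[K+] | intermediate
28 | C8–C9 enol triflate of 26 | c1ccccc1COCC[C@@H]1CC[C@]2([C@H](CCCO[Si](C(C)C)(C(C)C)C(C)C)C(OS(=O)(=O)C(F)(F)F)=CC[C@]2(C)O[Si](C(C)(C)C)(C(C)(C)C)O3)[C@H]13 | intermediate
29 | tert-butyldimethyl(prop-2-yn-1-yloxy)silane | C#CCO[Si](C)(C)C(C)(C)C | starting material
30 | tert-butyldimethyl{[2-(4,4,5,5-tetramethyl-1,3,2-dioxaborolan-2-yl)prop-2-en-1-yl]oxy}silane | C=C(CO[Si](C)(C)C(C)(C)C)B1OC(C)(C)C(C)(C)O1 | intermediate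
31 | diene: 9-{3-[(tert-butyldimethylsilyl)oxy]prop-1-en-2-yl}spiro[4.5]dec-8-ene (rest as in 28) | c1ccccc1COCC[C@@H]1CC[C@]2([C@H](CCCO[Si](C(C)C)(C(C)C)C(C)C)C(C(=C)CO[Si](C)(C)C(C)(C)C)=CC[C@]2(C)O[Si](C(C)(C)C)(C(C)(C)C)O3)[C@H]13 | intermediate
32 | (9Z)-9-{1-[(tert-butyldimethylsilyl)oxy]propan-2-ylidene} compound (CH2OSi on the C10 side) | c1ccccc1COCC[C@@H]1CC[C@]2([C@H](CCCO[Si](C(C)C)(C(C)C)C(C)C)/C(=C(/C)CO[Si](C)(C)C(C)(C)C)CC[C@]2(C)O[Si](C(C)(C)C)(C(C)(C)C)O3)[C@H]13 | intermediate
33 | debenzylated primary alcohol (C2 chain CH2CH2OH) | OCC[C@@H]1CC[C@]2([C@H](CCCO[Si](C(C)C)(C(C)C)C(C)C)/C(=C(/C)CO[Si](C)(C)C(C)(C)C)CC[C@]2(C)O[Si](C(C)(C)C)(C(C)(C)C)O3)[C@H]13 | intermediate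
34 | aldehyde (C2 chain CH2CHO) | O=CC[C@@H]1CC[C@]2([C@H](CCCO[Si](C(C)C)(C(C)C)C(C)C)/C(=C(/C)CO[Si](C)(C)C(C)(C)C)CC[C@]2(C)O[Si](C(C)(C)C)(C(C)(C)C)O3)[C@H]13 | intermediate
35 | (E)-N-cyclohexylimine of 34 | C1CCCCC1/N=C/C[C@@H]1CC[C@]2([C@H](CCCO[Si](C(C)C)(C(C)C)C(C)C)/C(=C(/C)CO[Si](C)(C)C(C)(C)C)CC[C@]2(C)O[Si](C(C)(C)C)(C(C)(C)C)O3)[C@H]13 | intermediate
36 | 6-methylhept-5-en-2-one | CC(=O)CCC=C(C)C | starting material
37 | lithium 6-methylhepta-1,5-dien-2-olate | [Li+].[O-]C(=C)CCC=C(C)C | intermediate
38 | 6-methylhepta-1,5-dien-2-yl trifluoromethanesulfonate | C=C(OS(=O)(=O)C(F)(F)F)CCC=C(C)C | intermediate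
39 | acrolein (prop-2-enal) | C=CC=O | starting material
40 | (2E)-8-methyl-4-methylidenenona-2,7-dienal | O=C/C=C/C(=C)CCC=C(C)C | intermediate
41 | lithium azaenolate of 35 (N-lithio enamide) | [Li]N(C1CCCCC1)C=C[C@@H]1CC[C@]2([C@H](CCCO[Si](C(C)C)(C(C)C)C(C)C)/C(=C(/C)CO[Si](C)(C)C(C)(C)C)CC[C@]2(C)O[Si](C(C)(C)C)(C(C)(C)C)O3)[C@H]13 | intermediate
42 | lithium alkoxide of the β-hydroxy imine (aldol adduct of 41 and 40; two new centres as a mixture) | C1CCCCC1N=CC(C(O[Li])/C=C/C(=C)CCC=C(C)C)[C@@H]1CC[C@]2([C@H](CCCO[Si](C(C)C)(C(C)C)C(C)C)/C(=C(/C)CO[Si](C)(C)C(C)(C)C)CC[C@]2(C)O[Si](C(C)(C)C)(C(C)(C)C)O3)[C@H]13 | intermediate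
43 | β-hydroxy aldehyde from hydrolysis of 42 | O=CC(C(O)/C=C/C(=C)CCC=C(C)C)[C@@H]1CC[C@]2([C@H](CCCO[Si](C(C)C)(C(C)C)C(C)C)/C(=C(/C)CO[Si](C)(C)C(C)(C)C)CC[C@]2(C)O[Si](C(C)(C)C)(C(C)(C)C)O3)[C@H]13 | intermediate
44 | (2E,4E)-2-[ring A C2]-10-methyl-6-methylideneundeca-2,4,9-trienal (ring part as in 32) | C=C(/C=C/C=C(/C=O)[C@@H]1CC[C@]2([C@H](CCCO[Si](C(C)C)(C(C)C)C(C)C)/C(=C(/C)CO[Si](C)(C)C(C)(C)C)CC[C@]2(C)O[Si](C(C)(C)C)(C(C)(C)C)O3)[C@H]13)CCC=C(C)C | intermediate
45 | corresponding (2E,4E)-trien-1-ol | C=C(/C=C/C=C(/CO)[C@@H]1CC[C@]2([C@H](CCCO[Si](C(C)C)(C(C)C)C(C)C)/C(=C(/C)CO[Si](C)(C)C(C)(C)C)CC[C@]2(C)O[Si](C(C)(C)C)(C(C)(C)C)O3)[C@H]13)CCC=C(C)C | intermediate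
46 | corresponding (2E,4E)-trien-1-yl acetate, fully silylated | C=C(/C=C/C=C(/COC(C)=O)[C@@H]1CC[C@]2([C@H](CCCO[Si](C(C)C)(C(C)C)C(C)C)/C(=C(/C)CO[Si](C)(C)C(C)(C)C)CC[C@]2(C)O[Si](C(C)(C)C)(C(C)(C)C)O3)[C@H]13)CCC=C(C)C | intermediate
47 | desilylated tetraol monoacetate (ring B allylic alcohol, Z) | C=C(/C=C/C=C(/COC(C)=O)[C@@H]1CC[C@]2([C@H](CCCO)/C(=C(/C)CO)CC[C@]2(C)O)[C@H]1O)CCC=C(C)C | intermediate
48 | CNP0204268.2: (2E,4E)-2-[(1S,2S,5S,6S,9Z,10R)-1,6-dihydroxy-10-(3-hydroxypropyl)-6-methyl-9-(1-oxopropan-2-ylidene)spiro[4.5]decan-2-yl]-10-methyl-6-methylideneundeca-2,4,9-trien-1-yl acetate | C=C(/C=C/C=C(/COC(C)=O)[C@@H]1CC[C@]2([C@H](CCCO)/C(=C(/C)C=O)CC[C@]2(C)O)[C@H]1O)CCC=C(C)C | target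

## Step count and least certain steps

Total step count: 29. Longest linear sequence: 25 steps (1–3, 5–16, 18–22, 25–29), from 3-bromocyclopent-2-en-1-one.

**Step 9 (key step).** Most likely to go wrong is the choice of migrating bond and the timing of ionisation. If the oxirane opens to a free tertiary cation before the shift, the ring CH2 may migrate in competition, a hydride may shift from the neighbouring oxirane carbon (Meinwald-type ketone), or the benzyl ether oxygen, which sits on the face opposite the oxirane oxygen, may attack the secondary oxirane carbon. Fallback: from 19, the tertiary hydroxyl is silylated with N-(trimethylsilyl)imidazole to the epoxy trimethylsilyl ether F1, and F1 is rearranged with TiCl4 in CH2Cl2 at −78 °C. In this variant the shift is terminated by a silyl oxocarbenium ion and the chloride-bearing Lewis acid keeps the transition state tight, so stepwise pathways are disfavoured; aqueous work-up returns the route at 20.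

**Step 4.** Most likely to go wrong is loss of regiochemical integrity or over-alkylation, through proton exchange between the enoxyborate and the product ketone, or sluggish alkylation of the borate. Fallback: from 1, bromide is displaced by addition–elimination with (PhMe2Si)2CuLi to give 3-[dimethyl(phenyl)silyl]cyclopent-2-en-1-one F2. F2 is reduced by the copper hydride system of step 2 with the opposite ligand antipode (CuCl, NaOt-Bu, (S)-p-tol-BINAP, Ph2SiH2) to the bis-enoxysilane F3, and F3 is allylated in the same flask with Bu4N[Ph3SiF2] and allyl bromide, returning at 12. Here the stereocentre is set by hydride delivery and the enolate is released by fluoride.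

**Step 8.** Most likely to go wrong is poor facial selectivity: the directing hydroxyl sits on a freely rotating carbon, and the stereocentres of the cyclopentanol may oppose the bias of the ring A chain. Fallback: from 18, reagent-controlled epoxidation with the fructose-derived chiral dioxirane (Shi epoxidation; ketone catalyst, Oxone, buffered MeCN/H2O), choosing the catalyst antipode that attacks the face anti to the chain, returning at 19. This fallback makes no compound outside the list (F0).

**Step 19.** Most likely to go wrong is lack of turnover, because the hindered 2,3-disubstituted diene may not reach the s-cis geometry at chromium, or loss of the catalyst by arene exchange with the benzyl group. Fallback: from 26, Peterson olefination with the lithium enolate of ethyl 2-(trimethylsilyl)propanoate gives the unsaturated ester as two geometric isomers, the (Z)-ester F4 and the (E)-ester F5. These are separated, and F5 is returned to the mixture by photochemical equilibration. F4 is reduced with i-Bu2AlH to the allylic alcohol F6, and F6 is silylated (t-BuMe2SiCl, imidazole) to return at 32. This fallback gives up stereocontrol in favour of separation and recycling.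

**Step 25.** Most likely to go wrong is conjugate addition of the azaenolate to the dienal, oligomerisation of the dienal, or retro-aldol and incomplete dehydration during hydrolysis. Fallback: from 34, Pinnick oxidation gives the acid F7 and Me3SiCHN2 gives the methyl ester F8. The lithium enolate of F8 (LiN(i-Pr)2) adds to 40 to give the β-hydroxy ester F9. Mesylation (MeSO2Cl, Et3N) gives F10 and elimination with DBU gives the (2E)-trienoate F11. Reduction of F11 with i-Bu2AlH returns at 45. The ester enolate is less basic toward the dienal and the elimination is separated from the addition.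

## Further compounds

F1 | step 9 | trimethylsilyl ether of 19 (carbinol O-SiMe3) | c1ccccc1COCC[C@@H]1CC[C@@]2([C@@]3(O[Si](C)(C)C)[C@H](CCCO[Si](C(C)C)(C(C)C)C(C)C)[C@@H]([Si](C)(C)c4ccccc4)CC3)O[C@@H]12
F2 | step 4 | 3-[dimethyl(phenyl)silyl]cyclopent-2-en-1-one | O=C1C=C([Si](C)(C)c2ccccc2)CC1
F3 | step 4 | bis({(3S)-3-[dimethyl(phenyl)silyl]cyclopent-1-en-1-yl}oxy)diphenylsilane | c1ccccc1[Si](C)(C)[C@H]1CCC(O[Si](c2ccccc2)(c2ccccc2)OC2=C[C@@H]([Si](C)(C)c3ccccc3)CC2)=C1
F0 | step 8 | none | none
F4 | step 19 | ethyl (2Z)-2-(spiro[4.5]decan-9-ylidene)propanoate derived from 26 (ester on the C10 side) | c1ccccc1COCC[C@@H]1CC[C@]2([C@H](CCCO[Si](C(C)C)(C(C)C)C(C)C)/C(=C(/C)C(=O)OCC)CC[C@]2(C)O[Si](C(C)(C)C)(C(C)(C)C)O3)[C@H]13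
F5 | step 19 | (2E)-isomer of F4 (ester on the C8 side) | c1ccccc1COCC[C@@H]1CC[C@]2([C@H](CCCO[Si](C(C)C)(C(C)C)C(C)C)/C(=C(\C)C(=O)OCC)CC[C@]2(C)O[Si](C(C)(C)C)(C(C)(C)C)O3)[C@H]13
F6 | step 19 | (2Z)-allylic alcohol from F4 | c1ccccc1COCC[C@@H]1CC[C@]2([C@H](CCCO[Si](C(C)C)(C(C)C)C(C)C)/C(=C(/C)CO)CC[C@]2(C)O[Si](C(C)(C)C)(C(C)(C)C)O3)[C@H]13
F7 | step 25 | carboxylic acid from 34 (C2 chain CH2CO2H) | OC(=O)C[C@@H]1CC[C@]2([C@H](CCCO[Si](C(C)C)(C(C)C)C(C)C)/C(=C(/C)CO[Si](C)(C)C(C)(C)C)CC[C@]2(C)O[Si](C(C)(C)C)(C(C)(C)C)O3)[C@H]13
F8 | step 25 | methyl ester of F7 | COC(=O)C[C@@H]1CC[C@]2([C@H](CCCO[Si](C(C)C)(C(C)C)C(C)C)/C(=C(/C)CO[Si](C)(C)C(C)(C)C)CC[C@]2(C)O[Si](C(C)(C)C)(C(C)(C)C)O3)[C@H]13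
F9 | step 25 | β-hydroxy ester from F8 and 40 (two new centres as a mixture) | COC(=O)C(C(O)/C=C/C(=C)CCC=C(C)C)[C@@H]1CC[C@]2([C@H](CCCO[Si](C(C)C)(C(C)C)C(C)C)/C(=C(/C)CO[Si](C)(C)C(C)(C)C)CC[C@]2(C)O[Si](C(C)(C)C)(C(C)(C)C)O3)[C@H]13
F10 | step 25 | methanesulfonate of F9 | COC(=O)C(C(OS(C)(=O)=O)/C=C/C(=C)CCC=C(C)C)[C@@H]1CC[C@]2([C@H](CCCO[Si](C(C)C)(C(C)C)C(C)C)/C(=C(/C)CO[Si](C)(C)C(C)(C)C)CC[C@]2(C)O[Si](C(C)(C)C)(C(C)(C)C)O3)[C@H]13
F11 | step 25 | methyl (2E,4E)-trienoate corresponding to 44 | C=C(/C=C/C=C(/C(=O)OC)[C@@H]1CC[C@]2([C@H](CCCO[Si](C(C)C)(C(C)C)C(C)C)/C(=C(/C)CO[Si](C)(C)C(C)(C)C)CC[C@]2(C)O[Si](C(C)(C)C)(C(C)(C)C)O3)[C@H]13)CCC=C(C)C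
A1 | alternative 1 | spirocyclic trans-2-(tert-butoxycarbonylmethyl)cyclopentanol with C9 dithiane and silylated C10 chain | CC(C)(C)OC(=O)C[C@@H]1CC[C@]2([C@H](CCCO[Si](C)(C)C(C)(C)C)C3(SCCCS3)CC[C@]2(C)O)[C@H]1O
A2 | alternative 1 | ring B aldehyde with quaternary C5 bearing CHO and an (E)-enoate chain | CC(C)(C)OC(=O)/C=C/CC[C@@]1(C=O)[C@H](CCCO[Si](C)(C)C(C)(C)C)C2(SCCCS2)CC[C@]1(C)O
A3 | alternative 2 | eight-membered unsaturated lactone fused to ring B at C9–C10 | COc1ccc(COCC[C@@H]2CC[C@]3([C@@H]4CCCOC(=O)/C(C)=C4/CC[C@]3(C)O)[C@H]2O[Si](C)(C)C(C)(C)C)cc1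
A4 | alternative 2 | C9 ketone with the chain oxygen acylated by 2-(diethoxyphosphoryl)propanoic acid | COc1ccc(COCC[C@@H]2CC[C@]3([C@H](CCCOC(=O)C(C)P(=O)(OCC)OCC)C(=O)CC[C@]3(C)O)[C@H]2O[Si](C)(C)C(C)(C)C)cc1
A5 | alternative 3 | spiro[4.5]decan-1-one ketol with C6 methyl carbinol, C9 dithiane and silylated C10 chain | C1CC[C@]2([C@H](CCCO[Si](C)(C)C(C)(C)C)C3(SCCCS3)CC[C@]2(C)O)C1=O
A6 | alternative 3 | (E)-2-alkylidenecyclopentanone with a dithiane-linked 3-oxobutyl arm | CC(=O)CCC1(SCCCS1)/C=C1\CCCC1=O
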